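**Retrosynthetic overview**

1. Rings and locants: ring A (cyclobutane) and ring B (cyclononane) are the caryophyllane part (C1–C15). Ring C is the dihydropyran (O, C4, C5, C7′H2, C2′, C3′). Ring D is the acyl-β-triketone ring (C1′–OH, C2′, C3′, C4′Me2, C5′=O, C6′–acyl).
2. Last disconnection, ring D: both ring bonds of C6′ (C6′–C1′ and C6′–C5′) are cut. This [5+1] double Claisen condensation leads back to the ring C diester 8 and the methyl carbon of (S)-3-methylpentan-2-one 12, and it copies the Claisen ring closure of the polyketide chain in acylphloroglucinol biosynthesis.
3. Enabling feature: C6′ is a triacylmethane carbon flanked by C1′ and C5′, and the other three atoms of ring D (the enol ether pair C2′=C3′ and the quaternary C4′) carry no hydrogen. Diester 8 therefore cannot enolize, and the product leaves the equilibrium as a stable triketonate.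
4. Ring C: inverse-electron-demand hetero-Diels–Alder reaction of the strained E-configured C4=C5 bond of (−)-β-caryophyllene 6 with the 2-methylene β-keto diester 7 (from 5 and formaldehyde); this sets C4 and C5.
5. Order of rings: A and B arrive with 6, ring C forms in step 2, ring D in step 4. Diester 5 comes from the malonate half-esters 1 and 2, ketone 12 from (S)-2-methylbutanoic acid 9.

Key step: step 4

Remark: the target is drawn as one enol tautomer of its cyclic β-triketone; the tautomers equilibrate and are treated as one compound. The terpene stereocenters correspond to natural (−)-β-caryophyllene (1R,9S), and the target is the (1R,4R,5S,9S) isomer with an (S)-2-methylbutanoyl group.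

**Route**

Step 1
Reactants: 1 3-methoxy-2,2-dimethyl-3-oxopropanoic acid; 2 potassium 3-methoxy-3-oxopropanoate (potassium methyl malonate)
Product: 5 dimethyl 2,2-dimethyl-3-oxopentanedioate, via acyl imidazolide 3 (not isolated), via acylmalonic half-ester 4 (not isolated)
Conditions: 1,1′-carbonyldiimidazole, THF, rt; then 2, MgCl2, Et3N, THF, rt → 45 °C; 1 M HCl
Reagents that add atoms: none
Why: Decarboxylative Claisen condensation of a magnesium malonate half-ester with an acyl imidazolide, the standard β-keto ester synthesis; the quaternary α-carbon of 1 excludes ketene formation and self-condensation, and no stereocenter is involved.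

Step 2
Reactants: 5 dimethyl 2,2-dimethyl-3-oxopentanedioate; 6 (−)-β-caryophyllene
Product: 8 ring C diester (dihydropyran trans-fused at C4–C5 of the caryophyllane, CO2Me on C2′, C(CH3)2CO2Me on C3′, 1R,4R,5S,9S), via methylene keto diester 7 (not isolated)
Conditions: (CH2O)n (3 equiv), 6 (2.5 equiv), ethylenediammonium diacetate (20 mol %), 1,4-dioxane, 90 °C, sealed tube
Reagents that add atoms: paraformaldehyde (as formaldehyde), C=O
Why: Domino Knoevenagel/inverse-electron-demand hetero-Diels–Alder reaction in which the 1-oxadiene of 7 (ketone C=O and the new C=CH2) adds to the strained, electron-rich C4=C5 bond of 6 (the exocyclic C8=C13 bond is far less reactive), with O going to the more substituted C4 and CH2 to C5; suprafacial addition to the E-alkene fixes the trans ring fusion (4-CH3 and 5-H anti), and attack on the outer face of the predominant βα/ββ conformers of 6, the face that peracids also take, should set 4R,5S, with the minor face isomer removed by chromatography.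

Step 3
Reactants: 9 (S)-2-methylbutanoic acid
Product: 12 (S)-3-methylpentan-2-one, via lithium carboxylate 10 (not isolated), via dilithium gem-diolate 11 (not isolated)
Conditions: MeLi (2.2 equiv), Et2O, −78 → 0 °C; inverse quench into cold 1 M HCl; used as a dried, titrated solution
Reagents that add atoms: methyllithium, [Li]C
Why: Addition of methyllithium to the lithium carboxylate gives a dilithium gem-diolate that cannot add a second equivalent and releases the ketone only on the acidic inverse quench; the α-stereocenter should be retained because the carboxylate is attacked at carbon faster than it is deprotonated and the ketone never meets base.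

Step 4
Reactants: 8 ring C diester; 12 (S)-3-methylpentan-2-one
Product: 15 CNP0591516.2 (target), via lithium enolate 13 (not isolated), via diketo ester 14 (not isolated)
Conditions: 12 (1.1 equiv), LiN(iPr)2 (1.15 equiv), THF, −78 °C; then 8 (1.0 equiv), LiN(SiMe3)2 (2.2 equiv), −78 °C → 40 °C; 1 M HCl
Reagents that add atoms: none
Why: The kinetic lithium enolate 13 (methyl side) acylates one ester of the non-enolizable diester 8 in a Claisen condensation, the resulting lithium β-diketonate 14 is C-acylated at the same carbon by the second ester, and the product is drained as its lithium β-triketonate, which makes both acylations irreversible. The closest known reaction types are the double Claisen condensation of a methyl ketone with a 1,2-diester that gives 2-acylindane-1,3-diones and the Claisen ring closure of 3,5,7-triketo esters to acylphloroglucinols, the ring-forming event of acylphloroglucinol biosynthesis. Ring D closes by 6-exo-trig attack of C6′ on an ester carbonyl, and because the second acylation is intramolecular, the order in which the two esters react does not change the product. No new stereocenter is formed; C1, C4, C5 and C9 are remote from the reacting centres, and the (S) centre of the side chain should survive because the enolate is formed irreversibly at the methyl carbon, LiN(SiMe3)2 acts as proton sink so that no neutral ketone is left to shuttle protons, and after the first acylation the centre lies next to a diketonate. The step needs C- over O-acylation and one ketone per diester: esters acylate enolates at carbon under thermodynamic control, 8 has no acidic hydrogen (C2′, C3′ and C4′ carry none), and with 12 in only slight excess the intramolecular second acylation should outrun a second intermolecular one.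

**Compound list**

1 | 3-methoxy-2,2-dimethyl-3-oxopropanoic acid (monomethyl 2,2-dimethylmalonate) | COC(=O)C(C)(C)C(=O)O | starting material
2 | potassium 3-methoxy-3-oxopropanoate (potassium methyl malonate) | [K+].[O-]C(=O)CC(=O)OC | starting material
3 | methyl 3-(1H-imidazol-1-yl)-2,2-dimethyl-3-oxopropanoate (acyl imidazolide) | COC(=O)C(C)(C)C(=O)n1ccnc1 | intermediate (not isolated)
4 | 3-methoxy-2-(3-methoxy-2,2-dimethyl-3-oxopropanoyl)-3-oxopropanoic acid (acylmalonic half-ester, formed as its magnesium chelate) | COC(=O)C(C(=O)O)C(=O)C(C)(C)C(=O)OC | intermediate (not isolated)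
5 | dimethyl 2,2-dimethyl-3-oxopentanedioate | COC(=O)CC(=O)C(C)(C)C(=O)OC | intermediate
6 | (−)-β-caryophyllene, (1R,4E,9S)-4,11,11-trimethyl-8-methylidenebicyclo[7.2.0]undec-4-ene | C=C1CC/C=C(\C)CC[C@@H]2[C@@H]1CC2(C)C | starting material
7 | dimethyl 2,2-dimethyl-4-methylidene-3-oxopentanedioate (methylene keto diester, heterodiene) | C=C(C(=O)OC)C(=O)C(C)(C)C(=O)OC | intermediate (not isolated)
8 | ring C diester: dihydropyran trans-fused at C4–C5 of the caryophyllane, CO2CH3 on C2′, 1-methoxy-2-methyl-1-oxopropan-2-yl on C3′, exocyclic C8=CH2 intact, (1R,4R,5S,9S) | C=C1CC[C@H]2CC(C(=O)OC)=C(O[C@]2(C)CC[C@@H]2[C@@H]1CC2(C)C)C(C)(C)C(=O)OC | intermediate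
9 | (S)-2-methylbutanoic acid | OC(=O)[C@@H](C)CC | starting material
10 | lithium (S)-2-methylbutanoate | [Li+].[O-]C(=O)[C@@H](C)CC | intermediate (not isolated)
11 | dilithium (S)-3-methylpentane-2,2-diolate | [Li+].[Li+].CC([O-])([O-])[C@@H](C)CC | intermediate (not isolated)
12 | (S)-3-methylpentan-2-one | CC(=O)[C@@H](C)CC | intermediate
13 | lithium (S)-3-methylpent-1-en-2-olate (kinetic enolate of 12) | [Li+].C=C([O-])[C@@H](C)CC | intermediate (not isolated)
14 | diketo ester: as 8, but the C2′ ester replaced by the (S)-4-methyl-3-oxohexanoyl group (β-diketone), C(CH3)2CO2CH3 on C3′ unchanged | C=C1CC[C@H]2CC(C(=O)CC(=O)[C@@H](C)CC)=C(O[C@]2(C)CC[C@@H]2[C@@H]1CC2(C)C)C(C)(C)C(=O)OC | intermediate (not isolated)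
15 | CNP0591516.2: rings A–D, 4′,4′-dimethyl, 1′-hydroxy, 5′-oxo, 6′-[(S)-2-methylbutanoyl], (1R,4R,5S,9S) | C=C1CC[C@H]2CC3=C(O[C@]2(C)CC[C@@H]2[C@@H]1CC2(C)C)C(C)(C)C(=O)C(C(=O)[C@@H](C)CC)=C3O | target

**Step count**

Total: 4 steps. Longest linear sequence: 3 steps (1 → 2 → 4); step 3 is a one-step branch.

**Steps most likely to fail, with fallbacks**

Step 4. Both esters of 8 are slow acyl acceptors (one is α-quaternary, the other a hindered vinylogous carbonate), so the intermolecular acylation may lag behind proton exchange of the enolate (erosion of the side-chain centre), stop after the first acylation, or give way to addition–elimination at C3′ with opening of ring C. The fallback sets out from 8 and comes back at 15; it replaces the esters by an activated acyl pair. Saponification of 8 (LiOH, aqueous 1,4-dioxane, 80 °C) should give the diacid F1. Dehydration with acetic anhydride should give the six-membered cyclic anhydride F2. Anhydrides are opened by ketone lithium enolates at −78 °C, so 13 (made from 12 as in step 4, with LiN(SiMe3)2 as proton sink) should give the diketo acid F3; opening at either anhydride carbonyl leads to a diketo acid that closes to the same ring. Cyclodehydration of F3 with N,N′-dicyclohexylcarbodiimide and 4-(dimethylamino)pyridine in CH2Cl2 (carbodiimide-mediated C-acylation of a β-diketone by enol ester formation and O-to-C acyl transfer) should then close ring D and give 15.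

Step 2. The acyclic heterodiene 7 may dimerize or add a second molecule of 5 faster than it is trapped by 6, its hindered ketone may leave the ester carbonyl to act as the oxadiene terminus, and facial selectivity on 6 may be modest. The fallback sets out from 5 and comes back at 8; it releases 7 from an isolated precursor at low temperature, without free amine or formaldehyde. Mannich reaction of 5 with N,N-dimethylmethyleneiminium iodide (CH2Cl2, rt) should give the racemic Mannich base dimethyl 4-[(dimethylamino)methyl]-2,2-dimethyl-3-oxopentanedioate F4. Methyl iodide should convert it into the trimethylammonium iodide F5. Stirring F5 with NaHCO3 and excess 6 in acetonitrile at rt to 40 °C should liberate 7 slowly by elimination, and its capture by 6 at this lower temperature should give 8, possibly with better face selectivity.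

Step 3. Ketone formed during the quench may be attacked by residual methyllithium (tertiary alcohol), some enolization may erode the stereocenter, and the volatile ketone may be lost on isolation. The fallback sets out from 9 and comes back at 12. Activation of 9 with 1,1′-carbonyldiimidazole and reaction with N,O-dimethylhydroxylamine hydrochloride should give (S)-N-methoxy-N,2-dimethylbutanamide F6. MeMgBr in THF at 0 °C forms a stable magnesium chelate with F6 that should release 12 only on work-up, without over-addition.

**Further compounds**

F1 | step 4 | ring C diacid (as 8 with both esters as CO2H) | C=C1CC[C@H]2CC(C(=O)O)=C(O[C@]2(C)CC[C@@H]2[C@@H]1CC2(C)C)C(C)(C)C(=O)O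
F2 | step 4 | cyclic anhydride of F1 (six-membered, C1′(=O)–O–C5′(=O)) | C=C1CC[C@H]2CC3=C(O[C@]2(C)CC[C@@H]2[C@@H]1CC2(C)C)C(C)(C)C(=O)OC3=O
F3 | step 4 | diketo acid (C2′ carries the (S)-4-methyl-3-oxohexanoyl group, C3′ carries C(CH3)2CO2H) | C=C1CC[C@H]2CC(C(=O)CC(=O)[C@@H](C)CC)=C(O[C@]2(C)CC[C@@H]2[C@@H]1CC2(C)C)C(C)(C)C(=O)O
F4 | step 2 | dimethyl 4-[(dimethylamino)methyl]-2,2-dimethyl-3-oxopentanedioate (racemic) | COC(=O)C(CN(C)C)C(=O)C(C)(C)C(=O)OC
F5 | step 2 | [2,4-bis(methoxycarbonyl)-4-methyl-3-oxopentyl]trimethylammonium iodide (racemic) | COC(=O)C(C[N+](C)(C)C)C(=O)C(C)(C)C(=O)OC.[I-]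
F6 | step 3 | (S)-N-methoxy-N,2-dimethylbutanamide | CON(C)C(=O)[C@@H](C)CC
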